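The litre per mole was the unit I reckoned in: a second-order rate constant integrated over time carries it, and I used that amount to hold the history up to a given hour of flasks charged with the same free catalyst.

| flask | substrate | reagent | free catalyst | time |
|---|---|---|---|---|
| maple | 300 mM | 300 mM | 9.00 mM |  |
| oak | 150 mM | 150 mM | 9.00 mM |  |
| larch | 300 mM | 450 mM | 9.00 mM |  |
| alder | 150 mM | 300 mM | 9.00 mM |  |
| birch | 65.0 mM | 300 mM | 9.00 mM | 100 h |

| run | time / h | [substrate] / mM |
|---|---|---|
| maple run | 4.0 | 280.8 |
| maple run | 6.8 | 271.3 |
| maple run | 12 | 253.1 |
| maple run | 20 | 234.1 |
| maple run | 34 | 210.7 |
| maple run | 58 | 194.2 |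
| maple run | 100 | 181.5 |
| oak run | 4.0 | 145.8 |
| oak run | 6.8 | 143.2 |
| oak run | 12 | 138.6 |
| oak run | 20 | 131.6 |
| oak run | 34 | 124.9 |
| oak run | 58 | 117.7 |
| oak run | 100 | 115.9 |
| larch run | 4.0 | 271.0 |
| larch run | 6.8 | 255.9 |
| larch run | 12 | 232.2 |
| larch run | 20 | 207.9 |
| larch run | 34 | 177.3 |
| larch run | 58 | 153.9 |
| larch run | 100 | 138.2 |
| alder run | 4.0 | 140.2 |
| alder run | 6.8 | 133.4 |
| alder run | 12 | 126.7 |
| alder run | 20 | 116.1 |
| alder run | 34 | 104.9 |
| alder run | 58 | 90.4 |
| alder run | 100 | 85.5 |

(standard deviation of a reading: 0.9 mM)

- apparent order in [reagent] of the starting rate, round the charge of the maple run (the rate where two percent of its substrate have turned into product)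
- apparent order in [substrate] of the starting rate, round the charge of the maple run (the rate where two percent of its substrate have turned into product) (one fixed amount of product, the same in the runs compared)
- substrate in the birch run at 100 h, as a share of the substrate charged

- Overall: substrate + reagent -> product, with free catalyst as catalyst.
- Constant volume, constant temperature.
- "The second partner" is reagent.
- An order is taken over about fifteen percent of the charge, up and down.

The first readings gave the orders. At 4.0 h the larch run had lost 1.51 times the substrate lost in the maple run, which gives an order in [reagent] of about 1.02. The alder run, with half the [substrate] of the maple run, had lost 0.510 of that amount, which gives an order in [substrate] of about 0.970. I therefore wrote the rate as k[substrate][reagent], with k free to change in time.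

The maple run has equal charges, so the rise in the reciprocal of its [substrate] up to 100 h is the integral of k, which was 2.18 L mol⁻¹. The birch run has the same charge of free catalyst as the maple run, so I carried this reading over to it. Multiplied by the excess of reagent over substrate in the birch run, it gives the reach, the rise in the logarithm of [reagent]/[substrate] up to that hour, a count of substrate lifetimes with the excess standing in for [reagent] as in a pseudo-first-order reckoning; it comes to 0.511. So the birch run should keep 54.0% of its substrate.

I tested whether one number was enough. It reckons 139 mM for the larch run against a reading of 138.2 mM, and 84.6 mM for the alder run against 85.5 mM. The oak run read 115.9 mM, higher than the reckoned 113 mM by 3.13 standard deviations of a reading. Taking the integral from the oak run instead moves the birch share to 57.2%.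

The forecast, which said "That looks like catalyst dying", gave orders of 1.03 in [reagent] and 1.03 in [substrate], and a birch share of 55%, between 51.5% and 59%. The simulation gives orders of 1.0 and 1.0, and a share of 54.3%.

    2 free catalyst ⇌ catalyst dimer, settled at all times (61.60 L mol⁻¹)
    catalyst dimer + substrate + reagent → product + catalyst dimer (37.80 L² mol⁻² h⁻¹)
    free catalyst → spent catalyst (0.02365 h⁻¹)
    free catalyst + impurity → spent catalyst

The birch reach is short because free catalyst passes into spent catalyst. The simulated birch run without that passing ends at 21.1% of the substrate charged, against 54.3% with it. Put through the same logarithm, the share as it stands gives a reach of 0.507, and the run without that passing gives 1.37.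

(The data are calculated with constants of no real substance; scatter was added.)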